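**Retrosynthetic overview**
1. Target 13 ⇐ homoallylic alcohol 10: the vinyl group is cleaved to the C9 alcohol and the isopropylidene acetal is removed.
2. 10 ⇐ aldehyde 7 + aryloxyallene 4: the C7–C8 bond is made with an (E)-γ-aryloxyallylborane, an α-oxygenated carbanion (d1) equivalent. It joins two carbons that are both natively electrophilic (carbonyl C and O-bearing C), sets both stereocentres and already carries the ring-B ether.
3. The same borane hydroborates the ring allyl group, so the propanol chain appears in the same operation.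
4. 4 ⇐ methoxyeugenol 1 + propargyl bromide 2; 7 ⇐ vanillin 5 + dioxanol 6.
5. Rings: none is built. Both arenes are bought, and the 1,3-dioxane is a temporary acetal that is opened in the last step.

Assumption: (+)-Ipc2BH (from (−)-α-pinene) is used as a purchased or pre-crystallised reagent, and a telescoped one-pot sequence is counted as one step.

**Step 1**
Reactants: 1 4-allyl-2,6-dimethoxyphenol (methoxyeugenol); 2 propargyl bromide (3-bromoprop-1-yne)
Product: 3 5-allyl-1,3-dimethoxy-2-(prop-2-yn-1-yloxy)benzene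
Conditions: K2CO3 (2 equiv), acetone, 56 °C, 6 h
Reagents that add atoms: none
Why: Williamson O-alkylation (SN2) of the phenoxide with a reactive propargylic bromide; both ortho positions are blocked, so no Claisen chemistry competes, and no stereocentre is formed.

**Step 2**
Reactants: 3 5-allyl-1,3-dimethoxy-2-(prop-2-yn-1-yloxy)benzene
Product: 4 5-allyl-1,3-dimethoxy-2-(propa-1,2-dien-1-yloxy)benzene
Conditions: t-BuOK (0.3 equiv), THF, 0 °C, 1 h; pH 7 quench, basic alumina plug, used at once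
Reagents that add atoms: none
Why: base-catalysed propargyl–allenyl prototropic isomerisation, in which the O–CH2–C≡C protons are removed by catalytic alkoxide and reprotonation at the alkyne terminus gives the aryloxyallene; at 0 °C in THF this should outrun migration of the ring allyl double bond.

**Step 3**
Reactants: 5 vanillin (4-hydroxy-3-methoxybenzaldehyde); 6 2,2-dimethyl-1,3-dioxan-5-ol
Product: 7 4-[(2,2-dimethyl-1,3-dioxan-5-yl)oxy]-3-methoxybenzaldehyde
Conditions: PPh3 (1.3 equiv), DIAD (1.3 equiv), THF, 0 → 40 °C, 16 h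
Reagents that add atoms: none
Why: Mitsunobu etherification, in which the acidic phenol of vanillin (pKa about 7.4) displaces the activated secondary alcohol; C5 of the dioxane is not stereogenic, so inversion is irrelevant, and the aldehyde is tolerated.

**Step 4**
Reactants: 4 5-allyl-1,3-dimethoxy-2-(propa-1,2-dien-1-yloxy)benzene; 7 4-[(2,2-dimethyl-1,3-dioxan-5-yl)oxy]-3-methoxybenzaldehyde
Product: 10 (1S,2R)-1-{4-[(2,2-dimethyl-1,3-dioxan-5-yl)oxy]-3-methoxyphenyl}-2-[4-(3-hydroxypropyl)-2,6-dimethoxyphenoxy]but-3-en-1-ol, via bis-borane 8 (not isolated), via borinate adduct 9 (not isolated)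
Conditions: (+)-Ipc2BH (2.15 equiv), THF, −25 → 0 °C, 4 h; then 7 (0.9 equiv), −78 °C, 4 h → 23 °C; then 3 M NaOH, 30% H2O2, 0 → 40 °C
Reagents that add atoms: hydrogen peroxide, OO
Why: Proposed new method: (+)-Ipc2BH delivers H to the central and B to the terminal carbon of the aryloxyallene to give the (E)-γ-aryloxyallylborane, while a second equivalent hydroborates the ring allyl group anti-Markovnikov to an alkyl–B(Ipc)2 that is inert to aldehydes; only the allylborane adds to 7, through a closed chair (Zimmerman–Traxler) transition state in which the E-aryloxy group and the aldehyde aryl are equatorial (anti, i.e. erythro) and the Ipc groups from (−)-α-pinene direct attack to the Re face (1S, hence 2R), and the oxidative work-up turns the spectator C–B bond into the side-chain alcohol; the closest known reaction type is the Brown-type hydroboration of alkoxyallenes or allenylboronates with Ipc2BH followed by asymmetric allylboration of an aldehyde.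

**Step 5**
Reactants: 10 (1S,2R)-1-{4-[(2,2-dimethyl-1,3-dioxan-5-yl)oxy]-3-methoxyphenyl}-2-[4-(3-hydroxypropyl)-2,6-dimethoxyphenoxy]but-3-en-1-ol
Product: 13 (1S,2R)-1-{4-[(1,3-dihydroxypropan-2-yl)oxy]-3-methoxyphenyl}-2-[4-(3-hydroxypropyl)-2,6-dimethoxyphenoxy]propane-1,3-diol, via aldehyde 11 (not isolated), via acetonide tetraol 12 (not isolated)
Conditions: O3, CH2Cl2–MeOH (4:1), Sudan Red 7B end point, −78 °C; NaBH4 (5 equiv), −78 → 0 °C; concentrate; AcOH–H2O (4:1), 40 °C, 2 h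
Reagents that add atoms: ozone, [O-][O+]=O
Why: ozonolysis of the only C=C (the dye end point is meant to spare the arenes) with immediate borohydride reduction, so the α-aryloxy aldehyde is reduced to the C9 alcohol before it can epimerise or undergo retro-aldol cleavage, followed by mild aqueous acetic acid hydrolysis of the isopropylidene acetal, which leaves both stereocentres untouched.

**Compound list**
1 | 4-allyl-2,6-dimethoxyphenol (methoxyeugenol) | C=CCc1cc(OC)c(O)c(OC)c1 | starting material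
2 | propargyl bromide | C#CCBr | starting material
3 | 5-allyl-1,3-dimethoxy-2-(prop-2-yn-1-yloxy)benzene | C=CCc1cc(OC)c(OCC#C)c(OC)c1 | intermediate
4 | 5-allyl-1,3-dimethoxy-2-(propa-1,2-dien-1-yloxy)benzene | C=CCc1cc(OC)c(OC=C=C)c(OC)c1 | intermediate
5 | vanillin | COc1cc(C=O)ccc1O | starting material
6 | 2,2-dimethyl-1,3-dioxan-5-ol | CC1(C)OCC(O)CO1 | starting material
7 | 4-[(2,2-dimethyl-1,3-dioxan-5-yl)oxy]-3-methoxybenzaldehyde | COc1cc(C=O)ccc1OC1COC(C)(C)OC1 | intermediate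
8 | bis-borane: [(2E)-3-{4-[3-(diisopinocampheylboryl)propyl]-2,6-dimethoxyphenoxy}prop-2-en-1-yl]diisopinocampheylborane (Ipc from (−)-α-pinene) | COc3cc(CCCB([C@H]1C[C@H]2C[C@@H]([C@@H]1C)C2(C)C)[C@H]1C[C@H]2C[C@@H]([C@@H]1C)C2(C)C)cc(OC)c3O/C=C/CB([C@H]1C[C@H]2C[C@@H]([C@@H]1C)C2(C)C)[C@H]1C[C@H]2C[C@@H]([C@@H]1C)C2(C)C | intermediate (not isolated)
9 | borinate adduct: (1S,2R)-1-{4-[(2,2-dimethyl-1,3-dioxan-5-yl)oxy]-3-methoxyphenyl}-2-{4-[3-(diisopinocampheylboryl)propyl]-2,6-dimethoxyphenoxy}but-3-en-1-yl diisopinocampheylborinate | COc3cc([C@H](OB([C@H]1C[C@H]2C[C@@H]([C@@H]1C)C2(C)C)[C@H]1C[C@H]2C[C@@H]([C@@H]1C)C2(C)C)[C@@H](C=C)Oc4c(OC)cc(CCCB([C@H]1C[C@H]2C[C@@H]([C@@H]1C)C2(C)C)[C@H]1C[C@H]2C[C@@H]([C@@H]1C)C2(C)C)cc4OC)ccc3OC5COC(C)(C)OC5 | intermediate (not isolated)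
10 | (1S,2R)-1-{4-[(2,2-dimethyl-1,3-dioxan-5-yl)oxy]-3-methoxyphenyl}-2-[4-(3-hydroxypropyl)-2,6-dimethoxyphenoxy]but-3-en-1-ol | COc1cc([C@H](O)[C@@H](C=C)Oc2c(OC)cc(CCCO)cc2OC)ccc1OC1COC(C)(C)OC1 | intermediate
11 | (2S,3S)-3-{4-[(2,2-dimethyl-1,3-dioxan-5-yl)oxy]-3-methoxyphenyl}-3-hydroxy-2-[4-(3-hydroxypropyl)-2,6-dimethoxyphenoxy]propanal | COc1cc([C@H](O)[C@@H](C=O)Oc2c(OC)cc(CCCO)cc2OC)ccc1OC1COC(C)(C)OC1 | intermediate (not isolated)
12 | (1S,2R)-1-{4-[(2,2-dimethyl-1,3-dioxan-5-yl)oxy]-3-methoxyphenyl}-2-[4-(3-hydroxypropyl)-2,6-dimethoxyphenoxy]propane-1,3-diol | COc1cc([C@H](O)[C@@H](CO)Oc2c(OC)cc(CCCO)cc2OC)ccc1OC1COC(C)(C)OC1 | intermediate (not isolated)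
13 | (1S,2R)-1-{4-[(1,3-dihydroxypropan-2-yl)oxy]-3-methoxyphenyl}-2-[4-(3-hydroxypropyl)-2,6-dimethoxyphenoxy]propane-1,3-diol | COc1cc([C@H](O)[C@@H](CO)Oc2c(OC)cc(CCCO)cc2OC)ccc1OC(CO)CO | target

**Totals**
Total steps: 5. Longest linear sequence: 4 (steps 1, 2, 4, 5).

**Three steps most likely to fail**

1. Step 4 (key coupling). The anti (erythro) outcome requires the allene-derived reagent to react as its E isomer, and I am relying on equilibration at 0 °C to provide it; a Z reagent would give the threo adduct. The regiochemistry of H–B addition to an aryloxyallene and the two hydroborations in one pot are also untested on this substrate. The fallback sets out from 4 and 7 and comes back at 10; it replaces direct anti-allylation by syn-allylation plus SN2 inversion of the carbinol. If the adduct is mainly threo, 4 is hydroborated at −40 °C with the antipodal (−)-Ipc2BH (from (+)-α-pinene) without equilibration, giving the (Z)-bis-borane F1. Addition of 7 at −78 °C then gives the syn borinate adduct F2 by Si-face attack, and NaOH/H2O2 releases the threo alcohol (1R,2R)-1-{4-[(2,2-dimethyl-1,3-dioxan-5-yl)oxy]-3-methoxyphenyl}-2-[4-(3-hydroxypropyl)-2,6-dimethoxyphenoxy]but-3-en-1-ol F3. A Mitsunobu reaction with 4-nitrobenzoic acid (PPh3, DIAD, toluene, 0 °C) esterifies the primary alcohol and inverts the benzylic carbinol, giving the bis(4-nitrobenzoate) of 10 F4, and K2CO3 in MeOH then liberates 10.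

2. Step 2 (allene formation). t-BuOK may also move the ring allyl double bond into conjugation or over-isomerise the allene to the 1-propynyl ether, and the aryloxyallene is acid-labile. The fallback sets out from 1 and comes back at 10; it removes the allyl group before any base is used. Compound 1 is hydroborated with 9-BBN (2.2 equiv, THF) to the O-boryl B-alkyl bis(9-BBN) species F5, which NaOH/H2O2 converts to 4-(3-hydroxypropyl)-2,6-dimethoxyphenol F6. Selective phenol alkylation with 2 and K2CO3 gives 3-[3,5-dimethoxy-4-(prop-2-yn-1-yloxy)phenyl]propan-1-ol F7, and t-BuOK (1.3 equiv, the alkoxide is a spectator) gives 3-[3,5-dimethoxy-4-(propa-1,2-dien-1-yloxy)phenyl]propan-1-ol F8. Under the conditions of step 4 the free hydroxyl is taken up as a borinate, so (+)-Ipc2BH (2.15 equiv) gives the O-borinate allylborane F9, aldehyde 7 gives the bis-borinate adduct F10, and the same oxidative work-up delivers 10.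

3. Step 5 (cleavage and unmasking). Ozone can attack the two electron-rich arenes, aldehyde 11 can epimerise or undergo retro-aldol cleavage if reduction lags, and the acid stage could ionise the benzylic alcohol. The fallback sets out from 10 and comes back at 12; it replaces ozone by a stepwise glycol cleavage with isolated intermediates. OsO4 (2 mol %) with NMO in acetone–water gives (1S,2S)-1-{4-[(2,2-dimethyl-1,3-dioxan-5-yl)oxy]-3-methoxyphenyl}-2-[4-(3-hydroxypropyl)-2,6-dimethoxyphenoxy]butane-1,3,4-triol (both C3 epimers) F11, which is isolated. NaIO4 in THF–pH 7 buffer at 0 °C cleaves it to 11, which is reduced at once with NaBH4 to 12. Compound 12 is isolated and hydrolysed in a separate operation (AcOH–H2O) to 13.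

**Further compounds**
F1 | step 4 | (Z)-bis-borane: [(2Z)-3-{4-[3-(diisopinocampheylboryl)propyl]-2,6-dimethoxyphenoxy}prop-2-en-1-yl]diisopinocampheylborane (Ipc from (+)-α-pinene) | COc3cc(CCCB([C@@H]1C[C@@H]2C[C@H]([C@H]1C)C2(C)C)[C@@H]1C[C@@H]2C[C@H]([C@H]1C)C2(C)C)cc(OC)c3O/C=C\CB([C@@H]1C[C@@H]2C[C@H]([C@H]1C)C2(C)C)[C@@H]1C[C@@H]2C[C@H]([C@H]1C)C2(C)C
F2 | step 4 | syn borinate adduct: (1R,2R)-1-{4-[(2,2-dimethyl-1,3-dioxan-5-yl)oxy]-3-methoxyphenyl}-2-{4-[3-(diisopinocampheylboryl)propyl]-2,6-dimethoxyphenoxy}but-3-en-1-yl diisopinocampheylborinate (Ipc from (+)-α-pinene) | COc3cc([C@@H](OB([C@@H]1C[C@@H]2C[C@H]([C@H]1C)C2(C)C)[C@@H]1C[C@@H]2C[C@H]([C@H]1C)C2(C)C)[C@@H](C=C)Oc4c(OC)cc(CCCB([C@@H]1C[C@@H]2C[C@H]([C@H]1C)C2(C)C)[C@@H]1C[C@@H]2C[C@H]([C@H]1C)C2(C)C)cc4OC)ccc3OC5COC(C)(C)OC5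
F3 | step 4 | (1R,2R)-1-{4-[(2,2-dimethyl-1,3-dioxan-5-yl)oxy]-3-methoxyphenyl}-2-[4-(3-hydroxypropyl)-2,6-dimethoxyphenoxy]but-3-en-1-ol | COc1cc([C@@H](O)[C@@H](C=C)Oc2c(OC)cc(CCCO)cc2OC)ccc1OC1COC(C)(C)OC1
F4 | step 4 | bis(4-nitrobenzoate) of 10 (benzylic ester 1S after inversion, plus side-chain ester) | COc1cc([C@H](OC(=O)c3ccc(cc3)[N+](=O)[O-])[C@@H](C=C)Oc2c(OC)cc(CCCOC(=O)c3ccc(cc3)[N+](=O)[O-])cc2OC)ccc1OC1COC(C)(C)OC1
F5 | step 2 | O-boryl B-alkyl bis(9-BBN) species from 1 | COc1cc(CCCB2C3CCCC2CCC3)cc(OC)c1OB1C2CCCC1CCC2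
F6 | step 2 | 4-(3-hydroxypropyl)-2,6-dimethoxyphenol | COc1cc(CCCO)cc(OC)c1O
F7 | step 2 | 3-[3,5-dimethoxy-4-(prop-2-yn-1-yloxy)phenyl]propan-1-ol | COc1cc(CCCO)cc(OC)c1OCC#C
F8 | step 2 | 3-[3,5-dimethoxy-4-(propa-1,2-dien-1-yloxy)phenyl]propan-1-ol | COc1cc(CCCO)cc(OC)c1OC=C=C
F9 | step 2 | O-borinate allylborane: 3-{4-[(1E)-3-(diisopinocampheylboryl)prop-1-en-1-yloxy]-3,5-dimethoxyphenyl}propyl diisopinocampheylborinate (Ipc from (−)-α-pinene) | COc3cc(CCCOB([C@H]1C[C@H]2C[C@@H]([C@@H]1C)C2(C)C)[C@H]1C[C@H]2C[C@@H]([C@@H]1C)C2(C)C)cc(OC)c3O/C=C/CB([C@H]1C[C@H]2C[C@@H]([C@@H]1C)C2(C)C)[C@H]1C[C@H]2C[C@@H]([C@@H]1C)C2(C)C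
F10 | step 2 | bis-borinate adduct: bis(diisopinocampheylborinate) of 10 at the benzylic and side-chain oxygens (1S,2R; Ipc from (−)-α-pinene) | COc3cc([C@H](OB([C@H]1C[C@H]2C[C@@H]([C@@H]1C)C2(C)C)[C@H]1C[C@H]2C[C@@H]([C@@H]1C)C2(C)C)[C@@H](C=C)Oc4c(OC)cc(CCCOB([C@H]1C[C@H]2C[C@@H]([C@@H]1C)C2(C)C)[C@H]1C[C@H]2C[C@@H]([C@@H]1C)C2(C)C)cc4OC)ccc3OC5COC(C)(C)OC5
F11 | step 5 | (1S,2S)-1-{4-[(2,2-dimethyl-1,3-dioxan-5-yl)oxy]-3-methoxyphenyl}-2-[4-(3-hydroxypropyl)-2,6-dimethoxyphenoxy]butane-1,3,4-triol (both C3 epimers) | COc1cc([C@H](O)[C@@H](C(O)CO)Oc2c(OC)cc(CCCO)cc2OC)ccc1OC1COC(C)(C)OC1
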